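The easy step came first: the chair added substrate and target in the last ash reading, got 99.7%, and the meeting agreed to read target from the substrate lost.

| flask | substrate | partner | free catalyst | remark | time |
|---|---|---|---|---|---|
| elm | 0.58 M | 2.5 equiv (fed, over 40 min) | 1 mol% | run made earlier; the fed solution adds 0.50 times the starting volume |  |
| maple | 0.58 M | 3.8 equiv (fed, over 40 min) | 1 mol% | run made earlier; the fed solution adds 0.50 times the starting volume |  |
| ash | 0.58 M | 5 equiv (fed, over 40 min) | 1.5 mol% | run made earlier; the fed solution adds 0.50 times the starting volume |  |
| flask | 0.58 M | 5.00 equiv (fed, over 40 min) | 1 mol% | the fed solution adds 0.50 times the starting volume | 5.0 h |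

| run | time / h | target / % | substrate / % |
|---|---|---|---|
| elm | 0.500 | 5.1 | 94.5 |
| elm | 1.00 | 11.3 | 88.8 |
| elm | 1.50 | 16.7 | 82.8 |
| elm | 2.00 | 22.6 | 76.7 |
| elm | 2.50 | 27.5 | 72.1 |
| elm | 3.00 | 32.7 | 67.1 |
| maple | 0.500 | 5.2 | 94.1 |
| maple | 1.00 | 12.5 | 87.6 |
| maple | 1.50 | 19.1 | 81.4 |
| maple | 2.00 | 24.2 | 75.7 |
| maple | 2.50 | 29.8 | 70.2 |
| maple | 3.00 | 34.8 | 64.7 |
| ash | 0.250 | 3.6 | 96.5 |
| ash | 0.833 | 13.7 | 86.0 |
| ash | 1.33 | 22.3 | 77.9 |
| ash | 2.00 | 31.5 | 68.3 |
| ash | 3.00 | 44.0 | 55.7 |

(scatter of a reading: 0.3 percentage points)

- what is said of target includes idle complex
- amounts are per litre of the starting volume; all of the dose is in the solution fed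
- steps thought possible: catalyst intermediate B -> spent catalyst; substrate + catalyst intermediate A -> catalyst intermediate B; catalyst intermediate B -> free catalyst + target; partner + free catalyst <-> catalyst intermediate A; 2 catalyst intermediate A <-> resting dimer; free catalyst + target <-> idle complex
- the reaction counts as stopped when no species that holds the substrate changes by six tenths of a point or more over the second half of the time

1. why nothing more happens at 5.0 h, or that something still does (it is still moving / the partner has run out first / forward and back rates have come level / no working catalyst is left / all of the substrate has reacted)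
2. amount of target at 5.0 h, in percent of the substrate charged

The process engineer proposed treating substrate after the feed as a first-order decay (pseudo-first-order) with constant k, the log-slope between the reading at 1.00 h or the nearest one after the feed and the last reading. This gave 0.140 h⁻¹ for elm, 0.152 h⁻¹ for maple and 0.200 h⁻¹ for ash.

The kineticist replied that elm and maple differ in partner, so their ratio gives a partner order a of 0.187, which carries maple up to the flask's charge at 0.159 h⁻¹. The engineer added that the maple line, run back to full substrate, starts at a lag t0 of 0.126 h, so the first answer for the flask is 54.0% target.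

The chair asked that this go back in. Taking each run's partner at mid-run, a becomes 0.175, k becomes 0.159 h⁻¹, and target stays at 54.0%.

Ash differs from the flask in loading, so the meeting took the catalyst order n, the power to which k follows the loading, as 0.568. The kineticist said a value between 0.5 and 1 fits catalyst held partly as resting dimer, a resting state. The reckoned substrate in the flask still falls 23 percentage points over the second half of the time, so the meeting concluded that it is still moving.

The forecast said it is still moving, with 54% target (51% to 56.5%), and read the runs as “catalyst resting mostly as the dimer”.

The flask gives 52.7% target and it is still moving, 1.3 points below the meeting's second round.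

    catalyst intermediate B → spent catalyst (k = 0.00330 min⁻¹)
    substrate + catalyst intermediate A → catalyst intermediate B (k = 2.90 M⁻¹ min⁻¹)
    catalyst intermediate B → free catalyst + target (k = 2.10 min⁻¹)
    partner + free catalyst ⇌ catalyst intermediate A (K = 14.0 M⁻¹, k = 1.00 M⁻¹ min⁻¹)
    2 catalyst intermediate A ⇌ resting dimer, settled at all times (K = 1300 M⁻¹)
    free catalyst + target ⇌ idle complex (K = 2.40 M⁻¹, k = 0.0290 M⁻¹ min⁻¹)

The neighbouring flask is this flask with 2.5 mol% of free catalyst. Carrying n over gives k = 0.268 h⁻¹, and so a first answer of 72.9% target. Putting its partner use back in gives 0.267 h⁻¹ and 72.8%, which leaves 27.2% substrate. That neighbour flask stands at 74.4% target, idle complex counted, with 25% of its substrate left.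

All runs are calculated from invented constants.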